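**Partner's price.** Up to 2 parts of partner go for each part of starting material that passes through the chain: one makes target, and one destroys that target as over-reaction product.

    partner + target → over-reaction product (k1 = 1.9 M⁻¹ min⁻¹)
    initiator → 2 initiating radical (k2 = 0.066 min⁻¹)
    starting material + initiating radical → capped initiator + first chain carrier (k3 = 34000 M⁻¹ s⁻¹)
    partner + first chain carrier → target + second chain carrier (k4 = 4.9 × 10⁵ M⁻¹ min⁻¹)
    2 second chain carrier → ended chains (k5 = 2.2 × 10⁶ M⁻¹ s⁻¹)
    starting material + second chain carrier → by-product + first chain carrier (k6 = 41000 M⁻¹ min⁻¹)

| setting | ash | larch | birch | oak |
|---|---|---|---|---|
| starting material | 0.30 M | 0.30 M | 0.30 M | 0.30 M |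
| partner | 0.0800 M | 0.150 M | 0.300 M | 0.600 M |
| initiator | 2.8 mM | 2.8 mM | 2.8 mM | 2.8 mM |
| time | 2.5 h | 2.5 h | 2.5 h | 2.5 h |

- amount of target at the end, in percent of the starting material charged for ash, larch, birch, oak, in this order
- the shape of the row from first to last (hardly changes / rises all the way / falls, then rises / falls all the way / rises, then falls)

- where a step has two of a species, its rate is k times that concentration squared, and two are used at each turn
- "hardly changes" means that all values lie within two and a half points (for a concentration: within two and a half percent of the largest)
- run time (ash): 2.5 h

**The balance.** Let y be the turns of the step from partner and first chain carrier, as a fraction of the starting material charged. Let p be the partner charge in the same measure: 0.267, 0.500, 1.00, 2.00 from ash to oak. Each turn of that step takes one partner and makes one target, and each over-reaction removes one of each. So partner minus target equals p minus 2y, and once partner is gone, target equals 2y minus p.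

**Which constants count.** Second chain carrier is reckoned at the level where termination matches initiation. Summed over the initiator's life, this gives a chain reach: 2 times the constant of starting material on second chain carrier, times the root of initiator charge over the product of the initiator constant and the termination constant. It comes to 1.47. The chain constant counts in full, and the three under the root count by their square root. The constants of radical capture, of partner on first chain carrier and of over-reaction do not stand in it. The reading time does not stand in it either, since the initiator half-life of 0.18 h is shorter than 2.5 h.

A first-order decay over that reach, with the chain reckoned as running throughout, turns a fraction 0.770 of the starting material. The partner ceiling, this fraction counted 2 times over, is 1.54. A reach multiplied by 2 gives 1.89, and one divided by 2 gives 1.04. Both lie between birch's p and oak's p.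

**Own reckoning.** Ash, larch and birch stand below the ceiling, so partner is expected to be the limiting reagent there. Their target then needs y at the moment partner runs out, which takes stepping, and this reckoning stops there. Oak's p stands above the ceiling, and this estimate puts the remainder at 23.0% of its partner. On that estimated remainder, target in oak has a half-life of 2.64 min, far shorter than 2.5 h.

**The forecast.** It gives 20.7%, 24.5%, 17.7%, 0.04%, shape rises, then falls, on the ground that "Over-reaction is fast, since each event removes partner and target together".

**The result.** The simulation gives 20.5%, 24.4%, 17.8%, 0.0348%, shape rises, then falls, turning at a partner charge of 0.15 M. The forecast stands within the margin.

**Oak's loss.** Ash, with p far under the ceiling, ends with 0% of its partner and 75.2% of its starting material. Oak, over the ceiling, keeps 22% of its partner, where the ceiling gave 23.0%. Over-reaction is the main reason for oak's low target: with that step struck out, target in oak stands at 77.5% instead of 0.0348%.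

The numbers are invented, and the outcome is calculated.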